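The readings are simulated for an exercise, noise included.

The constants I have for this flask are no rate constants, just its charges and Thursday's readings of the same flask so far.

- Thursday's: solid substrate 0.80 M; coupling partner 1.2 M; the very flask that is asked about, followed so far
- flask: solid substrate 0.80 M; coupling partner 1.20 M; time 12 min

Thursday's run (percent of the solid substrate charged)

| time / min | target / % | over-reaction product / % | solid substrate / % |
|---|---|---|---|
| 0.500 | 49.5 | 32.8 | 0 |
| 1.00 | 47.9 | 45.5 | 0.2 |
| 1.33 | 46.6 | 49.3 | 0.5 |
| 2.00 | 48.2 | 50.0 | 0 |
| 2.50 | 46.8 | 52.0 | 0 |

(each reading ± 1 percentage point)

- solid, in amounts per volume of the solution: solid substrate
- the analysis behind the earlier runs scatters by 1 percentage point, standard deviation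
- at the start none of the solid substrate is in solution
- what has only dissolved of solid substrate counts as not reacted
- the reaction counts as stopped when no species that holds the solid substrate changes by six tenths of a point or more over the second half of the time

* the state of affairs at 12 min: stopped, and by what, or still going (for what has run out or reacted, a solid counts together with what of it has only dissolved) (the coupling partner has run out first / it is still moving / forward and back rates have come level)
* amount of target at 12 min, in percent of the solid substrate charged
* amount of over-reaction product at 12 min, in percent of the solid substrate charged
* amount of target if the flask were left three thousand times as long, in percent of the solid substrate charged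

I reckon in fractions of the solid substrate charged. I take target to hold one coupling partner and over-reaction product two, so I carry the partner budget, coupling partner charged per solid substrate charged: 1.50. Counted that way, the last reading at 2.50 min already comes to 1.51. In this flask the budget is smaller than the 2 that full over-reaction takes, so I expect the coupling partner to be the limiting reagent. That reading leaves 1.20 % of the charge unaccounted for, and if that share stays, my reckoning gives target 47.6 % and over-reaction product 51.2 %.

The forecast says the coupling partner has run out first, with target 47.5 %, over-reaction product 51.2 % and, after the long wait, target 47.5 %, on the ground that “Once the partner is gone, nothing further can happen”.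

In the flask, the coupling partner has run out first, with target 46.2 %, over-reaction product 51.9 % and, after the long wait, target 46.2 %; the forecast holds on all four.

    starting material + coupling partner → target, rate k1*[starting material]*[coupling partner]^0.5 (k = 0.0830 /M^0.5/s)
    coupling partner + target → over-reaction product (k = 0.0550 /M/s)
    solid substrate ⇌ starting material, rate k3*(cs3 - [starting material]) while solid is left; crystals form when [starting material] > cs3 (solubility = 0.600 M, k = 1.50 /s)

This flask is at rest by 6.00 min, with coupling partner at 0 % of its charge and target at 46.2 %. Ten times the asked time, 120 min, shows target 46.2 % and over-reaction product 51.9 %, with 1.92 % still starting material. Counted by partners held, the end state comes to 1.50, against the budget of 1.50.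

In a neighbour flask with 0.20 M of solid substrate, the budget becomes 6.00, above 2, so I expect over-reaction product to take up the charge and 66.7 % of the coupling partner to remain. That neighbour gives over-reaction product 100 %, target 0 % and coupling partner 67 %.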